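**Retrosynthetic overview**
- The benzofuran furan ring is formed last, by a one-pot desilylative Sonogashira coupling and 5-endo-dig cyclisation between a free o-iodoresorcinol carrying the geranyl group and an aryl alkyne carrying the chiral dihydrobenzofuran.
- The western o-iodophenol comes from two successive directed ortho-lithiations of resorcinol bis-MOM ether (geranylation between the oxygens, then iodination), followed by MOM removal.
- The dihydrobenzofuran ring is formed first: its aryl C–O bond is closed photochemically by ipso-substitution of an ortho OMe by the secondary OH of a diol, leaving the C–O bond at the stereocentre untouched.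
- The single (R) stereocentre is bought in methyl (R)-glycidate, which is opened at C3 by an aryl-copper species from 1-bromo-2-iodo-3,5-dimethoxybenzene and then treated with MeMgBr.

Assumption: methyl (R)-glycidate (the enantiomer obtainable from L-serine) and 1,3-bis(methoxymethoxy)benzene are purchased; if the latter is not stocked it costs one extra step from resorcinol (MOMCl, i-Pr2NEt).

**Eastern fragment**

Step 1
Reactants: 1, 1-bromo-3,5-dimethoxybenzene
Product: 2, 1-bromo-2-iodo-3,5-dimethoxybenzene
Conditions: NIS (1.05 equiv), TFA (10 mol%), MeCN, 0 °C → rt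
Reagents that add atoms: N-iodosuccinimide, O=C1CCC(=O)N1I
Why: Electrophilic aromatic iodination goes to C2 (ortho to one OMe, para to the other) rather than the more hindered position between the two OMe groups, placing iodine between Br and OMe.

Step 2
Reactants: 2, 1-bromo-2-iodo-3,5-dimethoxybenzene (1.25 equiv); 3, methyl (R)-glycidate (1.0 equiv)
Product: 4, (2R)-1-(2-bromo-4,6-dimethoxyphenyl)-3-methylbutane-2,3-diol
Conditions: i-PrMgCl·LiCl, THF, −30 °C; CuI (10 mol%), 3, −40 → −20 °C; then MeMgBr (4 equiv), → 0 °C (one pot)
Reagents that add atoms: methylmagnesium bromide, C[Mg]Br (two CH3 groups)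
Why: Chemoselective I/Mg exchange (I far faster than Br), Cu-catalysed SN2 opening of the glycidate at its unsubstituted C3, then double Grignard addition to the ester; the C2–O bond of 3 is never broken, so its R configuration is carried into 4 unchanged.

Step 3
Reactants: 4, (2R)-1-(2-bromo-4,6-dimethoxyphenyl)-3-methylbutane-2,3-diol
Product: 5, 2-[(2R)-4-bromo-6-methoxy-2,3-dihydro-1-benzofuran-2-yl]propan-2-ol
Conditions: 3,6-di-t-Bu-9-mesityl-10-phenylacridinium BF4 (5 mol%), 455 nm LEDs, DCE/CF3CH2OH 1:1 (0.05 M), N2, rt, no base
Reagents that add atoms: none (MeOH is lost)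
Why: Proposed new method: an intramolecular cation-radical-accelerated SNAr (alkoxy-de-methoxylation), in which the excited acridinium (E*red about +2.1 V vs SCE) oxidises the dimethoxyarene (about +1.5–1.6 V) to its cation radical, the pendant secondary OH adds 5-exo to the adjacent ipso C–OMe carbon (the O-bearing carbons carry the positive charge, the C–Br carbon is meta to both OMe groups, and the tertiary OH would need a slower six-membered closure by a hindered oxygen), and loss of H+ and MeOH with back electron transfer from the acridine radical gives the aryl ether; the carbinol C–O bond is not broken, so the R centre is retained; the closest known reaction type is the acridinium-photocatalysed intermolecular substitution of methoxy groups on arenes by azoles and amines, here extended to a ring-forming O-nucleophile.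

Step 4
Reactants: 5, 2-[(2R)-4-bromo-6-methoxy-2,3-dihydro-1-benzofuran-2-yl]propan-2-ol
Product: 6, (2R)-4-bromo-2-(2-hydroxypropan-2-yl)-2,3-dihydro-1-benzofuran-6-ol
Conditions: NaSEt (4 equiv), DMF, 110 °C; pH 5 work-up
Reagents that add atoms: none
Why: Thiolate SN2 O-demethylation attacks only the methyl group (the other ether carbon is a hindered secondary centre), while the unactivated aryl bromide, the tertiary alcohol and the stereocentre are untouched.

Step 5
Reactants: 6, (2R)-4-bromo-2-(2-hydroxypropan-2-yl)-2,3-dihydro-1-benzofuran-6-ol; 7, ethynyltrimethylsilane (1.5 equiv)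
Product: 8, (2R)-2-(2-hydroxypropan-2-yl)-4-[(trimethylsilyl)ethynyl]-2,3-dihydro-1-benzofuran-6-ol
Conditions: Pd(PhCN)2Cl2 (3 mol%), P(t-Bu)3·HBF4 (6 mol%), CuI (3 mol%), i-Pr2NH, dioxane, 45 °C
Reagents that add atoms: none beyond 7
Why: Sonogashira coupling with a bulky electron-rich phosphine handles the electron-rich, ortho-substituted aryl bromide, and the free phenol and tertiary alcohol are tolerated under amine base.

**Western fragment**

Step 6
Reactants: 9, 1,3-bis(methoxymethoxy)benzene; 10, geranyl bromide [(2E)-1-bromo-3,7-dimethylocta-2,6-diene]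
Product: 11, 2-[(2E)-3,7-dimethylocta-2,6-dien-1-yl]-1,3-bis(methoxymethoxy)benzene
Conditions: n-BuLi (1.1 equiv), THF, 0 °C, 1 h; CuI (1.0 equiv), −40 °C; 10, −40 °C → rt
Reagents that add atoms: none beyond 10
Why: Directed ortho-metalation occurs at C2 between the two OMOM groups, and the aryl-copper species alkylates the primary allylic bromide by SN2 at C1, keeping the 2E geometry.

Step 7
Reactants: 11, 2-[(2E)-3,7-dimethylocta-2,6-dien-1-yl]-1,3-bis(methoxymethoxy)benzene
Product: 12, 2-[(2E)-3,7-dimethylocta-2,6-dien-1-yl]-4-iodo-1,3-bis(methoxymethoxy)benzene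
Conditions: n-BuLi (1.2 equiv), TMEDA, THF, −20 → 0 °C; I2 (1.3 equiv), −78 °C → rt; Na2S2O3 work-up
Reagents that add atoms: iodine, II
Why: A second OMOM-directed ortho-lithiation at C4 (kinetically preferred over benzylic deprotonation at or below 0 °C) is trapped by I2 at −78 °C faster than iodine can add to the alkenes.

Step 8
Reactants: 12, 2-[(2E)-3,7-dimethylocta-2,6-dien-1-yl]-4-iodo-1,3-bis(methoxymethoxy)benzene
Product: 13, 2-[(2E)-3,7-dimethylocta-2,6-dien-1-yl]-4-iodobenzene-1,3-diol
Conditions: HCl (about 1 M, from AcCl in MeOH), MeOH, 40 °C, monitored and stopped at full conversion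
Reagents that add atoms: none
Why: Acid-catalysed acetal methanolysis removes both MOM groups under dilute, mild conditions that are faster than acid-mediated cyclisation of the phenol onto the geranyl alkene.

**Union**

Step 9
Reactants: 8, (2R)-2-(2-hydroxypropan-2-yl)-4-[(trimethylsilyl)ethynyl]-2,3-dihydro-1-benzofuran-6-ol (1.1 equiv); 13, 2-[(2E)-3,7-dimethylocta-2,6-dien-1-yl]-4-iodobenzene-1,3-diol
Product: 14, mulberrofuran X
Conditions: Pd(PPh3)2Cl2 (5 mol%), CuI (10 mol%), CsF (3 equiv), Et3N, degassed DMF (trace H2O), 60 → 80 °C, Ar
Reagents that add atoms: none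
Why: Fluoride releases the terminal alkyne in situ (low concentration, little Glaser dimer), Sonogashira coupling occurs at the aryl iodide, and the ortho OH (the one between the iodide carbon and the geranyl carbon) then closes 5-endo-dig to the 2-arylbenzofuran, leaving the other OH as the 6-OH next to the 7-geranyl group; the stereocentre is remote and unaffected.

**Compound list**
1 | 1-bromo-3,5-dimethoxybenzene | COc1cc(OC)cc(Br)c1 | starting material
2 | 1-bromo-2-iodo-3,5-dimethoxybenzene | COc1cc(OC)c(I)c(Br)c1 | intermediate
3 | methyl (R)-glycidate [methyl (2R)-oxirane-2-carboxylate] | COC(=O)[C@H]1CO1 | starting material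
4 | (2R)-1-(2-bromo-4,6-dimethoxyphenyl)-3-methylbutane-2,3-diol | COc1cc(OC)c(C[C@@H](O)C(C)(C)O)c(Br)c1 | intermediate
5 | 2-[(2R)-4-bromo-6-methoxy-2,3-dihydro-1-benzofuran-2-yl]propan-2-ol | COc1cc(Br)c2C[C@H](C(C)(C)O)Oc2c1 | intermediate
6 | (2R)-4-bromo-2-(2-hydroxypropan-2-yl)-2,3-dihydro-1-benzofuran-6-ol | Oc1cc(Br)c2C[C@H](C(C)(C)O)Oc2c1 | intermediate
7 | ethynyltrimethylsilane | C#C[Si](C)(C)C | starting material
8 | (2R)-2-(2-hydroxypropan-2-yl)-4-[(trimethylsilyl)ethynyl]-2,3-dihydro-1-benzofuran-6-ol | C[Si](C)(C)C#Cc1cc(O)cc2c1C[C@H](C(C)(C)O)O2 | intermediate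
9 | 1,3-bis(methoxymethoxy)benzene | COCOc1cccc(OCOC)c1 | starting material
10 | geranyl bromide [(2E)-1-bromo-3,7-dimethylocta-2,6-diene] | CC(C)=CCC/C(C)=C/CBr | starting material
11 | 2-[(2E)-3,7-dimethylocta-2,6-dien-1-yl]-1,3-bis(methoxymethoxy)benzene | CC(C)=CCC/C(C)=C/Cc1c(OCOC)cccc1OCOC | intermediate
12 | 2-[(2E)-3,7-dimethylocta-2,6-dien-1-yl]-4-iodo-1,3-bis(methoxymethoxy)benzene | CC(C)=CCC/C(C)=C/Cc1c(OCOC)ccc(I)c1OCOC | intermediate
13 | 2-[(2E)-3,7-dimethylocta-2,6-dien-1-yl]-4-iodobenzene-1,3-diol | CC(C)=CCC/C(C)=C/Cc1c(O)ccc(I)c1O | intermediate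
14 | mulberrofuran X | CC(C)=CCC/C(C)=C/Cc1c(O)ccc2cc(-c3cc(O)cc4c3C[C@H](C(C)(C)O)O4)oc12 | target

**Totals**
Total steps: 9 (eastern 5, western 3, union 1).
Longest linear sequence: 6 steps (1 → 2 → 4 → 5 → 6 → 8 → 14).

**Three steps most likely to fail, with fallbacks**
1. Step 3, the proposed photochemical ring closure. The risks are closure through the tertiary OH to a chroman, benzylic C–C fragmentation of the diol cation radical, and low conversion. Fallback (known chemistry): form the ring C–O bond at the sp3 carbon with inversion. Open methyl (S)-glycidate with the aryl-copper reagent from 1-bromo-2-iodo-3,5-bis(methoxymethoxy)benzene to give the (S)-α-hydroxy ester, remove the MOM groups (HCl/MeOH), close the ring by intramolecular Mitsunobu etherification with the ortho phenol (PPh3, DIAD; inversion to the (R)-dihydrobenzofuran-2-carboxylate), then add MeMgBr to reach 6 directly.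
2. Step 2, the opening of the glycidate by a 2,6-disubstituted, ortho-bromo aryl-copper species. The risks are aryne formation, halohydrin formation and attack at the ester. Fallback: reverse the polarity of the C(sp2)–C(sp3) bond formation. Couple 2 at its C–I bond with the organozinc reagent from Boc-3-iodo-D-alanine methyl ester (Pd2(dba)3/SPhos Negishi coupling), remove Boc, convert the amine to the (R)-α-hydroxy acid by retentive diazotisation (NaNO2, aq. H2SO4), esterify, and add MeMgBr to give 4.
3. Step 9, the one-pot desilylation, coupling and cyclisation on unprotected polyphenols. The risks are alkyne homocoupling, incomplete cyclisation and oxidation of the iodoresorcinol. Fallback: separate the events and couple in protected form. Desilylate 8 (K2CO3, MeOH), run a standard Sonogashira coupling with the MOM-protected iodide 12 to the diarylacetylene, remove the MOM groups, and close the furan in a separate CuI- or Cs2CO3-mediated 5-endo-dig hydroalkoxylation.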